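**Retrosynthetic overview**
1. Last disconnection: the CH2 bridge, giving the chromene phenol (ring B half), the (S)-dearomatised acylphloroglucinol (ring A half) and a one-carbon iminium salt (Mannich, ortho-quinone methide, Michael addition).
2. Key disconnection: the pyran O–C(CH3)2 bond of the chromene, back to 3-prenyl-phlorisobutyrophenone. It is closed by an acyl-chelate-directed aerobic oxypalladation, so that of three hydroxyls the one next to the acyl group becomes the ring oxygen.
3. The prenyl phenol comes from phloroglucinol by Friedel–Crafts acylation with isobutyryl chloride and C-prenylation with prenyl bromide.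
4. The ring A half comes from 2-methylphloroglucinol by acylation, then enantioselective dearomative C-prenylation at the methyl-bearing carbon, which sets the only stereocentre.
5. Ring order: both carbocycles are bought as arenes. The pyran ring is the only ring made (early, on the ring B fragment); ring A is dearomatised before the two halves are joined in the last step.

Assumptions: the dearomatised ring is drawn in the tautomer of the given SMILES and (S) refers to that drawing; the (R,R)-ligand of the prenylation step is taken to give the (S)-product, and the (S,S)-ligand is used instead if the first run shows the opposite sense.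

**Route**

Step 1
Reactants: 1 phloroglucinol; 2 isobutyryl chloride
Product: 3 phlorisobutyrophenone (2-methyl-1-(2,4,6-trihydroxyphenyl)propan-1-one)
Conditions: AlCl3 (3 equiv), PhNO2/CH2Cl2, 0 °C → 40 °C; aq HCl
Reagents that add atoms: isobutyryl chloride (compound 2), CC(C)C(Cl)=O
Why: Friedel–Crafts C-acylation of the symmetric, highly activated triol stops at the monoketone because the AlCl3-chelated acyl group deactivates the ring; no stereocentre.

Step 2
Reactants: 3 phlorisobutyrophenone; 4 prenyl bromide
Product: 5 2-methyl-1-[2,4,6-trihydroxy-3-(3-methylbut-2-en-1-yl)phenyl]propan-1-one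
Conditions: 4 (0.9 equiv), KOH (1.0 equiv), H2O, 0 °C → rt; aq HCl
Reagents that add atoms: prenyl bromide (compound 4), CC(C)=CCBr
Why: C-alkylation of the ambident phloroglucinolate in water (hydrogen bonding shields oxygen, SN2 on the allylic bromide) gives the ortho-prenyl phenol; the two free ring carbons of 3 are equivalent and a deficit of bromide limits diprenylation; no stereocentre.

Step 3
Reactants: 5 2-methyl-1-[2,4,6-trihydroxy-3-(3-methylbut-2-en-1-yl)phenyl]propan-1-one
Product: 6 1-(5,7-dihydroxy-2,2-dimethyl-2H-chromen-8-yl)-2-methylpropan-1-one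
Conditions: Pd(OCOCF3)2 (5 mol %), pyridine (10 mol %), AcOH (5 equiv), 3 Å MS, O2 (1 atm), PhMe, 60 °C
Reagents that add atoms: none
Why: Proposed new method: acyl-chelate-directed aerobic oxypalladation, in which Pd(OCOCF3)2 exchanges a carboxylate for the 2-acylphenol unit of 5 to form a six-membered κ2-O,O chelate of divalent palladium (the binding mode of Pd(acac)2), only the chelate through the 2-OH can reach the prenyl alkene, the alkene inserts into the Pd–O bond (syn-oxypalladation, 6-endo, oxygen to the tertiary carbon), β-hydride elimination toward the benzylic CH2 gives the 2H-chromene and O2 reoxidises the palladium hydride, while the more acidic 4-OH cannot chelate and stays protonated in the AcOH-buffered, chloride-free medium, so the pyran oxygen ends next to the acyl group; closest known reaction type: Wacker-type aerobic oxidative cyclisation of 2-prenylphenols to 2,2-dimethyl-2H-chromenes with divalent palladium, where selection among several hydroxyls by chelation has not been shown.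

Step 4
Reactants: 7 2-methylphloroglucinol; 2 isobutyryl chloride
Product: 8 2-methyl-1-(2,4,6-trihydroxy-3-methylphenyl)propan-1-one
Conditions: AlCl3 (3 equiv), PhNO2/CH2Cl2, 0 °C → 40 °C; aq HCl
Reagents that add atoms: isobutyryl chloride (compound 2), CC(C)C(Cl)=O
Why: Friedel–Crafts C-acylation; the two free ring carbons of 7 are equivalent, so one regioisomer forms; no stereocentre.

Step 5
Reactants: 8 2-methyl-1-(2,4,6-trihydroxy-3-methylphenyl)propan-1-one; 9 prenyl acetate
Product: 10 (4S)-3,5-dihydroxy-4-methyl-4-(3-methylbut-2-en-1-yl)-2-(2-methylpropanoyl)cyclohexa-2,5-dien-1-one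
Conditions: Pd2(dba)3·CHCl3 (2.5 mol %), (1R,2R)-N,N'-bis[2-(diphenylphosphino)benzoyl]cyclohexane-1,2-diamine (Trost ligand, 7.5 mol %), Et3N (1.0 equiv), CH2Cl2, 0 °C → rt; aq HCl, then NaHCO3 extraction of the acidic product
Reagents that add atoms: prenyl acetate (compound 9), CC(=O)OCC=C(C)C
Why: Proposed new method: enantioselective dearomative C-prenylation, in which zerovalent palladium and the Trost ligand ionise 9 to a π-(1,1-dimethylallyl)palladium cation, the triethylammonium phenoxide of 8 (charge on the oxygen para to the acyl group) attacks the unsubstituted allyl terminus with its methyl-bearing ortho carbon (the more electron-rich of the two ortho carbons), any O-prenyl ether formed first is re-ionised by the catalyst, the product is a vinylogous acid (pKa about 5) removed irreversibly as its ammonium salt, and the chiral pocket distinguishes the two faces of the flat phenoxide (acyl-flanked against H-flanked edge) and so sets the quaternary stereocentre as (S); closest known reaction type: palladium-catalysed asymmetric allylic alkylation (Tsuji–Trost) in its dearomative mode on naphthols, and the racemic palladium-catalysed dearomative allylation of acylphloroglucinols.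

Step 6
Reactants: 6 1-(5,7-dihydroxy-2,2-dimethyl-2H-chromen-8-yl)-2-methylpropan-1-one; 11 Eschenmoser's salt; 10 (4S)-3,5-dihydroxy-4-methyl-4-(3-methylbut-2-en-1-yl)-2-(2-methylpropanoyl)cyclohexa-2,5-dien-1-one
Product: 13 CNP0301804.1 (the target), via chromene Mannich base 12 (not isolated)
Conditions: 6, 11 (1.0 equiv), NaOAc (1.1 equiv), MeCN, 0 °C → rt, 1 h; then 10 (1.0 equiv), 60 °C, N2
Reagents that add atoms: Eschenmoser's salt (compound 11), C=[N+](C)C.[I-]
Why: Mannich aminomethylation of the only free ring carbon of 6 is complete before 10 is added; the acidic trione 10 then protonates the amine, dimethylamine leaves to give the ortho-quinone methide of ring B, and the enol carbon of 10 (its only C–H position) adds in a Michael reaction, so only the mixed dimer can form and the quaternary stereocentre is not touched.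

**Compound list**
1 | phloroglucinol (benzene-1,3,5-triol) | Oc1cc(O)cc(O)c1 | starting material
2 | isobutyryl chloride (2-methylpropanoyl chloride) | CC(C)C(Cl)=O | starting material
3 | phlorisobutyrophenone, 2-methyl-1-(2,4,6-trihydroxyphenyl)propan-1-one | CC(C)C(=O)c1c(O)cc(O)cc1O | intermediate
4 | prenyl bromide (1-bromo-3-methylbut-2-ene) | CC(C)=CCBr | starting material
5 | 2-methyl-1-[2,4,6-trihydroxy-3-(3-methylbut-2-en-1-yl)phenyl]propan-1-one | CC(C)C(=O)c1c(O)cc(O)c(CC=C(C)C)c1O | intermediate
6 | 1-(5,7-dihydroxy-2,2-dimethyl-2H-chromen-8-yl)-2-methylpropan-1-one | CC(C)C(=O)c1c(O)cc(O)c2C=CC(C)(C)Oc12 | intermediate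
7 | 2-methylphloroglucinol (2-methylbenzene-1,3,5-triol) | Cc1c(O)cc(O)cc1O | starting material
8 | 2-methyl-1-(2,4,6-trihydroxy-3-methylphenyl)propan-1-one | CC(C)C(=O)c1c(O)cc(O)c(C)c1O | intermediate
9 | prenyl acetate (3-methylbut-2-en-1-yl acetate) | CC(=O)OCC=C(C)C | starting material
10 | (4S)-3,5-dihydroxy-4-methyl-4-(3-methylbut-2-en-1-yl)-2-(2-methylpropanoyl)cyclohexa-2,5-dien-1-one | CC(C)=CC[C@@]1(C)C(O)=CC(=O)C(C(=O)C(C)C)=C1O | intermediate
11 | Eschenmoser's salt (N,N-dimethylmethyleneiminium iodide) | C=[N+](C)C.[I-] | starting material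
12 | 1-{6-[(dimethylamino)methyl]-5,7-dihydroxy-2,2-dimethyl-2H-chromen-8-yl}-2-methylpropan-1-one (chromene Mannich base, not isolated) | CC(C)C(=O)c1c(O)c(CN(C)C)c(O)c2C=CC(C)(C)Oc12 | intermediate
13 | (4S)-2-{[5,7-dihydroxy-2,2-dimethyl-8-(2-methylpropanoyl)-2H-chromen-6-yl]methyl}-3,5-dihydroxy-4-methyl-4-(3-methylbut-2-en-1-yl)-6-(2-methylpropanoyl)cyclohexa-2,5-dien-1-one (CNP0301804.1) | CC(C)=CC[C@@]1(C)C(O)=C(Cc2c(O)c3c(c(C(=O)C(C)C)c2O)OC(C)(C)C=C3)C(=O)C(C(=O)C(C)C)=C1O | target

**Step count and risks**
Total steps: 6. Longest linear sequence: 4 steps (steps 1, 2, 3, 6); the other branch is steps 4, 5, 6.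

Three steps most likely to fail:

Step 3 (proposed new step). Risks are closure through the 4-OH (the 6-acyl chromene), acid- or palladium-mediated hydroalkoxylation to the chroman, and oxidation of the electron-rich arene. The fallback uses known chemistry; it sets out from 3 (bypassing 5) and comes back at 6. Compound 3 is condensed with 3-methylbut-2-enal under ethylenediammonium diacetate catalysis in refluxing toluene (Knoevenagel condensation, then oxa-6π electrocyclisation of the ortho-quinone methide). This gives 6 together with its regioisomer 1-(5,7-dihydroxy-2,2-dimethyl-2H-chromen-6-yl)-2-methylpropan-1-one F1, which is removed by chromatography.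

Step 5 (proposed new step). Risks are prenylation at the unsubstituted ring carbon (the aromatic isomer, which stays in the organic layer on NaHCO3 extraction), persistent O-prenyl ether, a second prenylation, and low enantioselectivity. The fallback uses known chemistry; it sets out from 8 and comes back at 10. NaOMe (2 equiv) and 4 in MeOH at 0 °C give racemic 3,5-dihydroxy-4-methyl-4-(3-methylbut-2-en-1-yl)-2-(2-methylpropanoyl)cyclohexa-2,5-dien-1-one F2, freed from aromatic by-products by NaHCO3 extraction. F2 is resolved by preparative chiral SFC on an amylose-based phase into 10 and (4R)-3,5-dihydroxy-4-methyl-4-(3-methylbut-2-en-1-yl)-2-(2-methylpropanoyl)cyclohexa-2,5-dien-1-one F3, which is discarded; the enantiomer to keep is assigned by ECD.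

Step 6. Risks are methylene exchange (retro-Mannich) leading to the two symmetric dimers, sluggish loss of dimethylamine at 60 °C, and attack of the iminium on the chromene alkene. The fallback changes the one-carbon unit to the aldehyde oxidation level; it sets out from 6 and comes back at 13. Vilsmeier–Haack formylation of 6 (POCl3, DMF, MeCN, 0 °C → rt, then water) gives 5,7-dihydroxy-2,2-dimethyl-8-(2-methylpropanoyl)-2H-chromene-6-carbaldehyde F4. Proline-catalysed Knoevenagel condensation of F4 with 10 (CH2Cl2, rt) gives 2-{[5,7-dihydroxy-2,2-dimethyl-8-(2-methylpropanoyl)-2H-chromen-6-yl]methylidene}-5-hydroxy-4-methyl-4-(3-methylbut-2-en-1-yl)-6-(2-methylpropanoyl)cyclohex-5-ene-1,3-dione F5 (configuration at the quaternary carbon as in 10, not isolated). Hantzsch ester reduces F5 in the same flask to 13 (three-component reductive alkylation), so the bridging carbon is bound to ring B before it ever meets ring A.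

**Further compounds**
F1 | step 3 | 1-(5,7-dihydroxy-2,2-dimethyl-2H-chromen-6-yl)-2-methylpropan-1-one | CC(C)C(=O)c1c(O)cc2OC(C)(C)C=Cc2c1O
F2 | step 5 | racemic 3,5-dihydroxy-4-methyl-4-(3-methylbut-2-en-1-yl)-2-(2-methylpropanoyl)cyclohexa-2,5-dien-1-one | CC(C)=CCC1(C)C(O)=CC(=O)C(C(=O)C(C)C)=C1O
F3 | step 5 | (4R)-3,5-dihydroxy-4-methyl-4-(3-methylbut-2-en-1-yl)-2-(2-methylpropanoyl)cyclohexa-2,5-dien-1-one | CC(C)=CC[C@]1(C)C(O)=CC(=O)C(C(=O)C(C)C)=C1O
F4 | step 6 | 5,7-dihydroxy-2,2-dimethyl-8-(2-methylpropanoyl)-2H-chromene-6-carbaldehyde | CC(C)C(=O)c1c(O)c(C=O)c(O)c2C=CC(C)(C)Oc12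
F5 | step 6 | 2-{[5,7-dihydroxy-2,2-dimethyl-8-(2-methylpropanoyl)-2H-chromen-6-yl]methylidene}-5-hydroxy-4-methyl-4-(3-methylbut-2-en-1-yl)-6-(2-methylpropanoyl)cyclohex-5-ene-1,3-dione, quaternary carbon as in 10 | CC(C)=CC[C@@]1(C)C(=O)C(=Cc2c(O)c3C=CC(C)(C)Oc3c(C(=O)C(C)C)c2O)C(=O)C(C(=O)C(C)C)=C1O
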